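**Plan**
- Retrosynthesis cuts ring B at C1'–C6' and C2'–C3'. This gives racemic 4-chloro-2,3-dimethoxycyclobutenone and a 2-(1-stannylvinyl)chromone. The C3' hydroxyl and the C4'/C5' methoxyls of ring B map onto the carbonyl and the two enol ether carbons of the four-membered ring, and C6' is its CHCl carbon.
- The stannane is cut at C–Sn to an enol triflate of a 2-acetylchromone. Ring C is cut at O1–C2 and C2–C3 to 2-hydroxy-3,4,5-trimethoxyacetophenone and a pyruvate ketal ester. The chloride is traced to dimethyl squarate.
- Forward: ring A is bought as 2,3,4-trimethoxybenzaldehyde, ring C is closed by Claisen condensation and cyclodehydration, and the vinyl tin handle is installed. Ring B is built last by Stille coupling and electrocyclic benzannulation, which frees the only phenol without any protecting group.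
- Stereochemistry: the target is achiral. The single stereocentre met on the way (C4 of the cyclobutenones) is racemic and ends as aromatic C6'.

Key step: step 8

Step 1
Reactants: 1 2,3,4-trimethoxybenzaldehyde
Product: 3 2,3,4-trimethoxyphenol, via 2,3,4-trimethoxyphenyl formate 2 (not isolated)
Conditions: 30% aq. H2O2, H2SO4 (cat.), MeOH, rt
Reagents that add atoms: hydrogen peroxide, OO
Why: Dakin oxidation, in which acid-catalysed Baeyer–Villiger migration of the electron-rich aryl group gives the aryl formate and methanol cleaves it to the phenol.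

Step 2
Reactants: 3 2,3,4-trimethoxyphenol
Product: 4 1-(2-hydroxy-3,4,5-trimethoxyphenyl)ethan-1-one
Conditions: AcOH, BF3·OEt2, 90 °C; then H2O
Reagents that add atoms: acetic acid, CC(=O)O
Why: BF3-promoted Fries-type ortho-acylation should place the acetyl group at C6, the only free position ortho to the hydroxyl and para to the C3 methoxyl, with the boron chelate of the product preventing further acylation until aqueous work-up.

Step 3
Reactants: 4 1-(2-hydroxy-3,4,5-trimethoxyphenyl)ethan-1-one; 5 methyl 2,2-dimethoxypropanoate
Product: 8 2-acetyl-6,7,8-trimethoxy-4H-chromen-4-one, via diketone 6 (not isolated), via ketal chromone 7 (not isolated)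
Conditions: NaH, THF, reflux; then conc. HCl, AcOH, 80 °C
Reagents that add atoms: water, O
Why: Crossed Claisen condensation of the acetophenone dianion with the non-enolisable ketal ester forms C2–C3, and acid then closes O1–C2 by cyclodehydration (the classical chromone synthesis from 1-(2-hydroxyaryl)-1,3-diketones, as used for chromone-2-carboxylates) while hydrolysing the ketal to the acetyl group.

Step 4
Reactants: 8 2-acetyl-6,7,8-trimethoxy-4H-chromen-4-one
Product: 9 1-(6,7,8-trimethoxy-4-oxo-4H-chromen-2-yl)ethenyl trifluoromethanesulfonate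
Conditions: KN(SiMe3)2, THF, −78 °C (ketone added to base); then PhNTf2, −78 to 0 °C; aq. NH4Cl
Reagents that add atoms: N-phenylbis(trifluoromethanesulfonimide), O=S(=O)(N(c1ccccc1)S(=O)(=O)C(F)(F)F)C(F)(F)F
Why: Enol triflate formation, in which the hindered amide base removes a proton from the acetyl methyl, the only enolisable position, and the potassium enolate is sulfonylated on oxygen by PhNTf2.

Step 5
Reactants: 9 1-(6,7,8-trimethoxy-4-oxo-4H-chromen-2-yl)ethenyl trifluoromethanesulfonate
Product: 10 6,7,8-trimethoxy-2-[1-(tributylstannyl)ethenyl]-4H-chromen-4-one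
Conditions: (Bu3Sn)2, Pd(PPh3)4 (cat.), LiCl, dioxane, 90 °C
Reagents that add atoms: hexabutyldistannane, CCCC[Sn](CCCC)(CCCC)[Sn](CCCC)(CCCC)CCCC
Why: Palladium-catalysed stannylation of an enol triflate, in which zerovalent palladium inserts into the C–OTf bond, chloride from LiCl stabilises the vinylpalladium species, and Sn–Sn transmetalation with reductive elimination fixes tin on the internal vinyl carbon.

Step 6
Reactants: 11 dimethyl squarate (3,4-dimethoxycyclobut-3-ene-1,2-dione)
Product: 12 racemic 4-hydroxy-2,3-dimethoxycyclobut-2-en-1-one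
Conditions: LiAlH(OtBu)3, THF, −78 to −40 °C; then aq. NH4Cl
Reagents that add atoms: none
Why: Mono 1,2-reduction of a cyclobutenedione, in which the bulky hydride adds once to one of the two equivalent carbonyls and the resulting alkoxide resists further reduction at low temperature; the new C4 centre is racemic and is erased later.

Step 7
Reactants: 12 racemic 4-hydroxy-2,3-dimethoxycyclobut-2-en-1-one
Product: 13 racemic 4-chloro-2,3-dimethoxycyclobut-2-en-1-one
Conditions: 1-chloro-N,N,2-trimethylprop-1-en-1-amine, CH2Cl2, −20 to 0 °C; used at once without chromatography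
Reagents that add atoms: 1-chloro-N,N,2-trimethylprop-1-en-1-amine, CC(C)=C(Cl)N(C)C
Why: Neutral deoxychlorination with an α-chloroenamine, in which the alcohol is converted to an alkoxyiminium chloride that collapses by direct chloride attack at C4, with no free acid present to trigger ionisation and allylic transposition toward the cyclobutenedione.

Step 8
Reactants: 13 racemic 4-chloro-2,3-dimethoxycyclobut-2-en-1-one; 10 6,7,8-trimethoxy-2-[1-(tributylstannyl)ethenyl]-4H-chromen-4-one
Product: 17 3'-hydroxy-4',5',6,7,8-pentamethoxyflavone (CNP0265341.0), via 4-alkenylcyclobutenone 14 (not isolated), via dienylketene 15 (not isolated), via cyclohexadienone 16 (not isolated)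
Conditions: Pd2(dba)3 (cat.), tri(2-furyl)phosphine (cat.), dioxane, 50 °C, then 100 °C
Reagents that add atoms: none
Why: Zerovalent palladium inserts into the allylic C4–Cl bond of 13 to give an oxocyclobutenyl palladium chloride, the 1-chromonylvinyl group is transferred from tin, and reductive elimination at C4 forms C1'–C6' and releases 14; on warming, 14 opens by conrotatory four-electron ring opening to dienylketene 15, the ketene carbon closes onto the vinyl CH2 to give dienone 16, and enolisation delivers phenol 17. The closest known reaction type is the Stille coupling of 4-chloro-2-cyclobutenones with alkenylstannanes followed by thermal benzannulation to phenols. Ring B closes by a thermal six-electron disrotatory electrocyclisation that forms C2'–C3' and is made irreversible by aromatisation. No stereocentre is created, since the racemic C4 centre of 13 and 14 becomes the aromatic C6'–H. The step needs coupling at C4 and not at C2 of the oxocyclobutenyl palladium intermediate; this should be secured because C4 is the unsubstituted terminus and bond formation there restores the conjugated vinylogous ester, whereas C2 carries a methoxyl, and because the ring opening is reversible the ketene isomer with the alkenyl group turned inward is drained by cyclisation. The ketene carbon thus ends as C3'–OH and C2 and C3 as C4' and C5', so ring B needs no protecting group.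

**Compound list**
1 | 2,3,4-trimethoxybenzaldehyde | COc1ccc(C=O)c(OC)c1OC | starting material
2 | 2,3,4-trimethoxyphenyl formate | COc1ccc(OC=O)c(OC)c1OC | intermediate
3 | 2,3,4-trimethoxyphenol | COc1ccc(O)c(OC)c1OC | intermediate
4 | 1-(2-hydroxy-3,4,5-trimethoxyphenyl)ethan-1-one | CC(=O)c1cc(OC)c(OC)c(OC)c1O | intermediate
5 | methyl 2,2-dimethoxypropanoate | COC(=O)C(C)(OC)OC | starting material
6 | 1-(2-hydroxy-3,4,5-trimethoxyphenyl)-4,4-dimethoxypentane-1,3-dione | CC(OC)(OC)C(=O)CC(=O)c1cc(OC)c(OC)c(OC)c1O | intermediate
7 | 2-(1,1-dimethoxyethyl)-6,7,8-trimethoxy-4H-chromen-4-one | CC(OC)(OC)c1cc(=O)c2cc(OC)c(OC)c(OC)c2o1 | intermediate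
8 | 2-acetyl-6,7,8-trimethoxy-4H-chromen-4-one | CC(=O)c1cc(=O)c2cc(OC)c(OC)c(OC)c2o1 | intermediate
9 | 1-(6,7,8-trimethoxy-4-oxo-4H-chromen-2-yl)ethenyl trifluoromethanesulfonate | C=C(OS(=O)(=O)C(F)(F)F)c1cc(=O)c2cc(OC)c(OC)c(OC)c2o1 | intermediate
10 | 6,7,8-trimethoxy-2-[1-(tributylstannyl)ethenyl]-4H-chromen-4-one | CCCC[Sn](CCCC)(CCCC)C(=C)c1cc(=O)c2cc(OC)c(OC)c(OC)c2o1 | intermediate
11 | dimethyl squarate (3,4-dimethoxycyclobut-3-ene-1,2-dione) | COC1=C(OC)C(=O)C1=O | starting material
12 | racemic 4-hydroxy-2,3-dimethoxycyclobut-2-en-1-one | COC1=C(OC)C(O)C1=O | intermediate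
13 | racemic 4-chloro-2,3-dimethoxycyclobut-2-en-1-one | COC1=C(OC)C(Cl)C1=O | intermediate
14 | racemic 2,3-dimethoxy-4-[1-(6,7,8-trimethoxy-4-oxo-4H-chromen-2-yl)ethenyl]cyclobut-2-en-1-one | COC1=C(OC)C(C(=C)c2cc(=O)c3cc(OC)c(OC)c(OC)c3o2)C1=O | intermediate
15 | (3E)-2,3-dimethoxy-5-(6,7,8-trimethoxy-4-oxo-4H-chromen-2-yl)hexa-1,3,5-trien-1-one (ketene carbon and chromonylvinyl group cis) | O=C=C(OC)/C(OC)=C\C(=C)c1cc(=O)c2cc(OC)c(OC)c(OC)c2o1 | intermediate
16 | 2,3-dimethoxy-5-(6,7,8-trimethoxy-4-oxo-4H-chromen-2-yl)cyclohexa-2,4-dien-1-one | COC1=C(OC)C(=O)CC(c2cc(=O)c3cc(OC)c(OC)c(OC)c3o2)=C1 | intermediate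
17 | 2-(3-hydroxy-4,5-dimethoxyphenyl)-6,7,8-trimethoxy-4H-chromen-4-one (CNP0265341.0) | COc1cc(-c2cc(=O)c3cc(OC)c(OC)c(OC)c3o2)cc(O)c1OC | target

**Totals**
Total step count: 8. Longest linear sequence: 6 steps (steps 1, 2, 3, 4, 5, 8); the squarate branch (steps 6, 7) joins at step 8.

**Steps most likely to fail**

Step 8. The chloride may ionise and lose chloromethane before oxidative addition. Reductive elimination may occur at the methoxy-bearing terminus of the oxocyclobutenyl palladium species and give the regioisomeric arene. Transmetalation of the hindered 1-substituted vinylstannane may be slow enough for cine substitution or protodestannylation to take over. The fallback builds ring B from a ready-made arene and sets out from 4. Claisen–Schmidt condensation of 4 with commercial 3-(benzyloxy)-4,5-dimethoxybenzaldehyde (KOH, EtOH, rt) would give (E)-3-[3-(benzyloxy)-4,5-dimethoxyphenyl]-1-(2-hydroxy-3,4,5-trimethoxyphenyl)prop-2-en-1-one F1. Oxidative cyclisation of the 2'-hydroxychalcone (I2 cat., DMSO, 130 °C) would give 2-[3-(benzyloxy)-4,5-dimethoxyphenyl]-6,7,8-trimethoxy-4H-chromen-4-one F2. Hydrogenolysis of the benzyl ether (H2, palladium on carbon, EtOAc, rt) would then come back to the route at 17.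

Step 7. The activated hydroxyl may ionise, with allylic transposition of the leaving group to the methoxy-bearing carbon and loss of chloromethane to the cyclobutenedione, either during chlorination or on handling. The fallback sets out from 12 and avoids the chloride. Acetylation under basic conditions (Ac2O, pyridine, DMAP cat., CH2Cl2, 0 °C) would give the storable allylic ester 2,3-dimethoxy-4-oxocyclobut-2-en-1-yl acetate F3. F3 would then take the place of 13 in the coupling with stannane 10 (Pd2(dba)3, tri(2-furyl)phosphine, LiCl, DMF, 60 °C then 100 °C). The oxocyclobutenyl palladium intermediate would arise by ionisation of the allylic acetate, as in the known coupling of allylic acetates with organostannanes, and the cascade through 14, 15 and 16 would come back to the route at 17.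

Step 5. The newly formed vinylstannane may undergo Stille homocoupling with unreacted triflate, and protodestannylation may occur on purification. The fallback sets out from 9 and installs tin by hydrometalation instead of Sn–Sn transfer. Dehydrotriflation with DBU (CH2Cl2, 0 °C to rt) would give 2-ethynyl-6,7,8-trimethoxy-4H-chromen-4-one F4. Palladium-catalysed hydrostannation (Bu3SnH, PdCl2(PPh3)2 cat., THF, 0 °C) should place tin on the internal carbon, as is usual for terminal alkynes conjugated to acceptor groups, and come back to the route at 10.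

**Further compounds**
F1 | step 8 | (E)-3-[3-(benzyloxy)-4,5-dimethoxyphenyl]-1-(2-hydroxy-3,4,5-trimethoxyphenyl)prop-2-en-1-one | COc1cc(C(=O)/C=C/c2cc(OC)c(OC)c(OCc3ccccc3)c2)c(O)c(OC)c1OC
F2 | step 8 | 2-[3-(benzyloxy)-4,5-dimethoxyphenyl]-6,7,8-trimethoxy-4H-chromen-4-one | COc1cc(-c2cc(=O)c3cc(OC)c(OC)c(OC)c3o2)cc(OCc2ccccc2)c1OC
F3 | step 7 | 2,3-dimethoxy-4-oxocyclobut-2-en-1-yl acetate (racemic) | CC(=O)OC1C(=O)C(OC)=C1OC
F4 | step 5 | 2-ethynyl-6,7,8-trimethoxy-4H-chromen-4-one | C#Cc1cc(=O)c2cc(OC)c(OC)c(OC)c2o1
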